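**Plan**
Numbering (daucane): C1 = quaternary C–CH3, C2–C3 = the CH2–CH2 of the five-membered ring, C4 = C(OH)(iPr), C5 = ring-fusion CH, C6 = CH–O, C7–C10 = rest of the seven-membered ring (C8=C9).
Retrosynthetic cuts: vanillate C–O; C4–isopropyl (ketone at C4); C2–C3 (the five-membered ring goes back to a cyclopropane C1–C2–C5); the CH2 C2 itself; C5–C4; the seven-membered ring back to 2,5-dimethylanisole.
Enabling feature: C2 is a CH2 on quaternary C1 beside ring-fusion C5, and C4 is oxygenated. The five-membered ring is therefore a vinylcyclopropane in disguise (cyclopropane C1–C2–C5 carrying the enol ether C4(OEt)=C3H2 on C5), and the missing β-hydrogen at C1 keeps a metal-mediated ring expansion clean.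
Forward: seven-membered ring first (Birch reduction, dibromocarbene ring expansion), then the three-membered ring (Stille coupling, hydroxyl-directed cyclopropanation), then the five-membered ring by strain-releasing ring expansion, then isopropyl addition and esterification.
Stereochemistry: C6 from a CBS reduction; C1 from delivery of CH2 syn to the C6 hydroxyl; C5 by equilibration next to the C4 ketone (trans fusion); C4 by addition to the less hindered ketone face.

Key step: step 7

Remark: for the hydroazulenone formed in the key step, the trans-fused C5 epimer (C4 anti to the C6 silyloxy group) is assumed to be the thermodynamically preferred one.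

Step 1
Reactants: 1 2,5-dimethylanisole
Product: 2 1-methoxy-2,5-dimethylcyclohexa-1,4-diene
Conditions: Li, NH3 (l), t-BuOH, THF, −78 to −33 °C
Reagents that add atoms: none
Why: Birch reduction protonates the two unsubstituted ring carbons ortho and meta to the methoxy group, so that all three donor substituents stay on the two remaining double bonds of the 1,4-diene.

Step 2
Reactants: 2 1-methoxy-2,5-dimethylcyclohexa-1,4-diene
Product: 4 2-bromo-3,6-dimethylcyclohepta-2,5-dien-1-one, via dibromocarbene adduct 3 (not isolated)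
Conditions: CHBr3, KOtBu, pentane, −20 °C; then AgNO3, CaCO3, acetone–H2O, 0 °C to rt
Reagents that add atoms: bromoform BrC(Br)Br; water O
Why: Electrophilic dibromocarbene should add to the most electron-rich double bond (the tetrasubstituted enol ether), and silver-assisted loss of bromide opens the cyclopropane to an oxygen-stabilised allyl cation that water turns into the 2-bromo enone (dihalocarbene ring expansion of a cyclic enol ether); no stereocenter remains.

Step 3
Reactants: 4 2-bromo-3,6-dimethylcyclohepta-2,5-dien-1-one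
Product: 5 (1S)-2-bromo-3,6-dimethylcyclohepta-2,5-dien-1-ol
Conditions: (R)-2-methyl-CBS-oxazaborolidine (20 mol %), catecholborane, toluene, −78 °C
Reagents that add atoms: none
Why: Corey–Bakshi–Shibata reduction, in which the 2-bromoalkenyl group acts as the large substituent, so the (R)-oxazaborolidine should deliver hydride to the face that gives the (S)-carbinol (C6), the stereocenter from which all others are relayed; catecholborane at low temperature leaves the alkenes alone.

Step 4
Reactants: 5 (1S)-2-bromo-3,6-dimethylcyclohepta-2,5-dien-1-ol; 6 tributyl(1-ethoxyethenyl)stannane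
Product: 7 (1S)-2-(1-ethoxyethenyl)-3,6-dimethylcyclohepta-2,5-dien-1-ol
Conditions: Pd(PPh3)4 (5 mol %), CuI (10 mol %), CsF, DMF, 45 °C
Reagents that add atoms: none
Why: Stille coupling of the alkenyl bromide (copper iodide and fluoride accelerate the hindered case) installs C4 and C3 as a 1-ethoxyvinyl group, already at the oxidation level of the later C4 ketone, without touching the carbinol.

Step 5
Reactants: 7 (1S)-2-(1-ethoxyethenyl)-3,6-dimethylcyclohepta-2,5-dien-1-ol
Product: 8 (1S,2S,7S)-1-(1-ethoxyethenyl)-4,7-dimethylbicyclo[5.1.0]oct-4-en-2-ol (cyclopropane CH2 cis to OH)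
Conditions: Sm, HgCl2 (cat.), CH2I2, THF, −78 °C to rt
Reagents that add atoms: diiodomethane ICI
Why: Simmons–Smith-type cyclopropanation with a samarium carbenoid, in which the metal alkoxide of the allylic alcohol should deliver CH2 (C2) to the adjacent tetrasubstituted double bond on the face of the oxygen and so fix quaternary C1 (and C5) relative to C6, while the homoallylic enol ether and ring alkene, which this alkoxide-bound reagent does not reach, stay intact.

Step 6
Reactants: 8 (1S,2S,7S)-1-(1-ethoxyethenyl)-4,7-dimethylbicyclo[5.1.0]oct-4-en-2-ol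
Product: 9 tert-butyl{[(1S,2S,7S)-1-(1-ethoxyethenyl)-4,7-dimethylbicyclo[5.1.0]oct-4-en-2-yl]oxy}dimethylsilane
Conditions: TBSCl, imidazole, DMAP (cat.), DMF, 40 °C
Reagents that add atoms: tert-butyldimethylsilyl chloride CC(C)(C)[Si](C)(C)Cl
Why: Standard silylation under non-acidic conditions that spare the enol ether; the silyl ether later blocks retro-aldol and elimination pathways of the β-oxygenated ketone and tolerates the nickel catalyst and the organometallic addition.

Step 7
Reactants: 9 tert-butyl{[(1S,2S,7S)-1-(1-ethoxyethenyl)-4,7-dimethylbicyclo[5.1.0]oct-4-en-2-yl]oxy}dimethylsilane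
Product: 11 (3aS,4S,8aR)-4-(tert-butyldimethylsilyloxy)-6,8a-dimethyl-1,2,3a,4,5,8-hexahydroazulen-3(8aH)-one, via bicyclic enol ether 10 (not isolated)
Conditions: Ni(cod)2 (10 mol %), IPr [1,3-bis(2,6-diisopropylphenyl)imidazol-2-ylidene] (20 mol %), toluene, 60 °C; then 10 % aq. oxalic acid, THF, rt
Reagents that add atoms: water O
Why: Zerovalent nickel bearing the carbene ligand binds the 1-ethoxyvinyl group of 9 and inserts into the adjacent cyclopropane bond C5–C2 to give an η3-(2-ethoxyallyl)(alkyl)nickel metallacycle, and C–C reductive elimination between C2 and the allyl terminus C3 forms the C2–C3 bond, so that the strain of the three-membered ring pays for a net 1,3-shift (vinylcyclopropane-to-cyclopentene rearrangement). The closest known reaction types are the Ni(cod)2/N-heterocyclic-carbene-catalysed isomerisation of vinylcyclopropanes to cyclopentenes and the thermal rearrangement of cyclopropyl ketone enol ethers to cyclopentanone enol ethers. The five-membered ring C1–C2–C3–C4–C5 closes by ring expansion of the cyclopropane C1–C2–C5 (both vinyl carbons C3 and C4 are taken into the ring, C5 stays the common atom), while the seven-membered ring is only a spectator. C1 is not touched and keeps the configuration set by the hydroxyl-directed cyclopropanation; C5 becomes trigonal in enol ether 10 and is set again in the acidic hydrolysis, where protonation and equilibration through the enol should favour the epimer with H5 anti to the angular methyl and C4 anti to the C6 silyloxy group (trans ring fusion). The step needs cleavage of C5–C2 and not of C5–C1, and no β-hydride loss from the alkylnickel: quaternary C1 secures both, because insertion into C5–C1 would need a tertiary alkyl–nickel bond and the C2–nickel intermediate has no β-hydrogen. The catalysed variant at 60 °C is chosen because the methyl group on C1 is cis to the vinyl group, so that heating to the temperature of the uncatalysed rearrangement should instead trigger a homodienyl 1,5-hydrogen shift.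

Step 8
Reactants: 11 (3aS,4S,8aR)-4-(tert-butyldimethylsilyloxy)-6,8a-dimethyl-1,2,3a,4,5,8-hexahydroazulen-3(8aH)-one
Product: 12 (3R,3aS,4S,8aR)-4-(tert-butyldimethylsilyloxy)-6,8a-dimethyl-3-(propan-2-yl)-1,2,3,3a,4,5,8,8a-octahydroazulen-3-ol
Conditions: iPrMgCl, CeCl3, THF, −78 °C
Reagents that add atoms: isopropylmagnesium chloride CC(C)[Mg]Cl
Why: Organocerium addition suppresses enolisation of the hindered ketone, and the nucleophile should approach the cyclopentanone face syn to H5, away from the C5–C6 branch and the angular methyl, so that the new hydroxyl ends up cis to the angular methyl (C4 R).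

Step 9
Reactants: 12 (3R,3aS,4S,8aR)-4-(tert-butyldimethylsilyloxy)-6,8a-dimethyl-3-(propan-2-yl)-1,2,3,3a,4,5,8,8a-octahydroazulen-3-ol
Product: 13 jaeschkeanadiol [(3R,3aS,4S,8aR)-6,8a-dimethyl-3-(propan-2-yl)-1,2,3,3a,4,5,8,8a-octahydroazulene-3,4-diol]
Conditions: Bu4NF, THF, 50 °C
Reagents that add atoms: none
Why: Fluoride-induced cleavage of the secondary silyl ether frees the C6 hydroxyl without touching any stereocenter or the tertiary alcohol.

Step 10
Reactants: 13 jaeschkeanadiol; 14 4-acetoxy-3-methoxybenzoic acid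
Product: 15 (3R,3aS,4S,8aR)-3-hydroxy-6,8a-dimethyl-3-(propan-2-yl)-1,2,3,3a,4,5,8,8a-octahydroazulen-4-yl 4-acetoxy-3-methoxybenzoate
Conditions: DCC, DMAP (cat.), CH2Cl2, rt
Reagents that add atoms: none
Why: Steglich esterification should acylate only the secondary C6 hydroxyl, because the tertiary C4 hydroxyl does not react under these conditions, and the phenol is masked as its acetate to prevent self-acylation.

Step 11
Reactants: 15 (3R,3aS,4S,8aR)-3-hydroxy-6,8a-dimethyl-3-(propan-2-yl)-1,2,3,3a,4,5,8,8a-octahydroazulen-4-yl 4-acetoxy-3-methoxybenzoate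
Product: 16 teferin [(3R,3aS,4S,8aR)-3-hydroxy-6,8a-dimethyl-3-(propan-2-yl)-1,2,3,3a,4,5,8,8a-octahydroazulen-4-yl 4-hydroxy-3-methoxybenzoate]
Conditions: pyrrolidine, CH2Cl2, 0 °C to rt
Reagents that add atoms: none
Why: Aminolysis should cleave the activated aryl acetate much faster than the hindered secondary benzoate and so release the free phenol of the target.

**Compound list**
1 | 2,5-dimethylanisole | COc1cc(C)ccc1C | starting material
2 | 1-methoxy-2,5-dimethylcyclohexa-1,4-diene | COC1=C(C)CC=C(C)C1 | intermediate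
3 | 7,7-dibromo-1-methoxy-3,6-dimethylbicyclo[4.1.0]hept-3-ene (racemic) | COC12CC(C)=CCC1(C)C2(Br)Br | intermediate
4 | 2-bromo-3,6-dimethylcyclohepta-2,5-dien-1-one | O=C1CC(C)=CCC(C)=C1Br | intermediate
5 | (1S)-2-bromo-3,6-dimethylcyclohepta-2,5-dien-1-ol | O[C@H]1CC(C)=CCC(C)=C1Br | intermediate
6 | tributyl(1-ethoxyethenyl)stannane | CCCC[Sn](CCCC)(CCCC)C(=C)OCC | starting material
7 | (1S)-2-(1-ethoxyethenyl)-3,6-dimethylcyclohepta-2,5-dien-1-ol | O[C@H]1CC(C)=CCC(C)=C1C(=C)OCC | intermediate
8 | (1S,2S,7S)-1-(1-ethoxyethenyl)-4,7-dimethylbicyclo[5.1.0]oct-4-en-2-ol (cyclopropane CH2 cis to OH) | O[C@H]1CC(C)=CC[C@@]2(C)C[C@@]12C(=C)OCC | intermediate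
9 | tert-butyl{[(1S,2S,7S)-1-(1-ethoxyethenyl)-4,7-dimethylbicyclo[5.1.0]oct-4-en-2-yl]oxy}dimethylsilane | CC(C)(C)[Si](C)(C)O[C@H]1CC(C)=CC[C@@]2(C)C[C@@]12C(=C)OCC | intermediate
10 | tert-butyl{[(4S,8aR)-3-ethoxy-6,8a-dimethyl-1,2,4,5,8,8a-hexahydroazulen-4-yl]oxy}dimethylsilane | CC(C)(C)[Si](C)(C)O[C@H]1CC(C)=CC[C@@]2(C)CCC(OCC)=C12 | intermediate
11 | (3aS,4S,8aR)-4-(tert-butyldimethylsilyloxy)-6,8a-dimethyl-1,2,3a,4,5,8-hexahydroazulen-3(8aH)-one (trans-fused) | CC(C)(C)[Si](C)(C)O[C@H]1CC(C)=CC[C@@]2(C)CCC(=O)[C@H]12 | intermediate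
12 | (3R,3aS,4S,8aR)-4-(tert-butyldimethylsilyloxy)-6,8a-dimethyl-3-(propan-2-yl)-1,2,3,3a,4,5,8,8a-octahydroazulen-3-ol | CC(C)(C)[Si](C)(C)O[C@H]1CC(C)=CC[C@@]2(C)CC[C@@](O)(C(C)C)[C@H]12 | intermediate
13 | jaeschkeanadiol [(3R,3aS,4S,8aR)-6,8a-dimethyl-3-(propan-2-yl)-1,2,3,3a,4,5,8,8a-octahydroazulene-3,4-diol] | O[C@H]1CC(C)=CC[C@@]2(C)CC[C@@](O)(C(C)C)[C@H]12 | intermediate
14 | 4-acetoxy-3-methoxybenzoic acid | COc1cc(C(=O)O)ccc1OC(C)=O | starting material
15 | (3R,3aS,4S,8aR)-3-hydroxy-6,8a-dimethyl-3-(propan-2-yl)-1,2,3,3a,4,5,8,8a-octahydroazulen-4-yl 4-acetoxy-3-methoxybenzoate | COc1cc(C(=O)O[C@H]2CC(C)=CC[C@@]3(C)CC[C@@](O)(C(C)C)[C@H]23)ccc1OC(C)=O | intermediate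
16 | teferin [(3R,3aS,4S,8aR)-3-hydroxy-6,8a-dimethyl-3-(propan-2-yl)-1,2,3,3a,4,5,8,8a-octahydroazulen-4-yl 4-hydroxy-3-methoxybenzoate] | COc1cc(C(=O)O[C@H]2CC(C)=CC[C@@]3(C)CC[C@@](O)(C(C)C)[C@H]23)ccc1O | target

**Step count**
Total steps: 11. Longest linear sequence: 11 steps (1 to 16); 6 and 14 are purchased.

**Steps most likely to fail**

Step 7. The nickel may fail to insert into the crowded, electron-rich alkoxyvinylcyclopropane, or the metallacycle may collapse to ring-opened dienes instead of eliminating reductively. Protonation at C5 during the hydrolysis may also occur without reaching the favourable epimer. Fallback (the C2–C3 bond is closed by an aldol condensation instead of the ring expansion), setting out from 9 and coming back at 11: mild aqueous acid hydrolyses the enol ether to the cyclopropyl methyl ketone F1. Me2AlSPh opens the cyclopropane by homoconjugate attack of thiolate at the CH2 carbon to give the γ-phenylsulfanyl ketone F2. NaIO4 oxidises the sulfide to the sulfoxide F3. A Pummerer rearrangement (trifluoroacetic anhydride, 2,6-lutidine, then aqueous NaHCO3) unveils the keto aldehyde F4. Intramolecular aldol condensation (KOH, MeOH, 0 °C) between the methyl ketone and the non-enolisable aldehyde gives the cyclopentenone F5. Conjugate reduction with [(Ph3P)CuH]6 then returns to 11, where C5 is equilibrated as in the main route.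

Step 5. Chemoselectivity may be lost (methylene transfer to the enol ether double bond or to the ring alkene), or transfer to the tetrasubstituted alkene may be too slow. Fallback (C4 and C3 are carried through the cyclopropanation as an inert alkyne and the oxygen is added afterwards), setting out from 5 and coming back at 11: Sonogashira coupling of 5 with ethynyltrimethylsilane (PdCl2(PPh3)2, CuI, iPr2NH) gives the enynol F6. Hydroxyl-directed Simmons–Smith cyclopropanation with the zinc carbenoid (Et2Zn, CH2I2, CH2Cl2, 0 °C) gives the alkynylcyclopropanol F7. Silylation (TBSCl, imidazole) gives the silyl ether F8. Gold-catalysed hydration with loss of the alkynyl silyl group ((IPr)AuCl, AgSbF6, aqueous dioxane) gives the methyl ketone F1 of the first fallback. LiN(iPr)2 and Me3SiCl convert it into the silyl enol ether F9, which is rearranged under the nickel conditions of step 7 to the bicyclic silyl enol ether F10 and hydrolysed to 11.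

Step 8. The hindered ketone may be enolised, or the secondary organometallic may transfer hydride instead of adding to the carbonyl; base-induced loss of the β-silyloxy group is a further risk. Fallback (an sp2 nucleophile without β-hydrogen, then hydrogenation), setting out from 11 and coming back at 12: addition of isopropenylmagnesium bromide with CeCl3 gives the isopropenyl carbinol F11 with the same facial preference. Hydrogenation of its 1,1-disubstituted double bond with RhCl(PPh3)3 and H2, which should leave the trisubstituted ring alkene untouched, gives 12.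

**Further compounds**
F1 | step 7 | 1-[(1S,2S,7S)-2-(tert-butyldimethylsilyloxy)-4,7-dimethylbicyclo[5.1.0]oct-4-en-1-yl]ethan-1-one | CC(C)(C)[Si](C)(C)O[C@H]1CC(C)=CC[C@@]2(C)C[C@@]12C(C)=O
F2 | step 7 | 1-[(1S,2S,7R)-2-(tert-butyldimethylsilyloxy)-4,7-dimethyl-7-(phenylsulfanylmethyl)cyclohept-4-en-1-yl]ethan-1-one | CC(C)(C)[Si](C)(C)O[C@H]1CC(C)=CC[C@@](C)(CSc2ccccc2)[C@@H]1C(C)=O
F3 | step 7 | 1-[(1S,2S,7R)-2-(tert-butyldimethylsilyloxy)-4,7-dimethyl-7-(phenylsulfinylmethyl)cyclohept-4-en-1-yl]ethan-1-one (configuration at sulfur not defined) | CC(C)(C)[Si](C)(C)O[C@H]1CC(C)=CC[C@@](C)(CS(=O)c2ccccc2)[C@@H]1C(C)=O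
F4 | step 7 | (1R,6S,7S)-7-acetyl-6-(tert-butyldimethylsilyloxy)-1,4-dimethylcyclohept-3-ene-1-carbaldehyde | CC(C)(C)[Si](C)(C)O[C@H]1CC(C)=CC[C@@](C)(C=O)[C@@H]1C(C)=O
F5 | step 7 | (3aS,4S,8aS)-4-(tert-butyldimethylsilyloxy)-6,8a-dimethyl-3a,4,5,8-tetrahydroazulen-3(8aH)-one | CC(C)(C)[Si](C)(C)O[C@H]1CC(C)=CC[C@@]2(C)C=CC(=O)[C@H]12
F6 | step 5 | (1S)-3,6-dimethyl-2-[(trimethylsilyl)ethynyl]cyclohepta-2,5-dien-1-ol | O[C@H]1CC(C)=CCC(C)=C1C#C[Si](C)(C)C
F7 | step 5 | (1R,2S,7S)-4,7-dimethyl-1-[(trimethylsilyl)ethynyl]bicyclo[5.1.0]oct-4-en-2-ol (cyclopropane CH2 cis to OH) | O[C@H]1CC(C)=CC[C@@]2(C)C[C@@]12C#C[Si](C)(C)C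
F8 | step 5 | tert-butyl{[(1R,2S,7S)-4,7-dimethyl-1-[(trimethylsilyl)ethynyl]bicyclo[5.1.0]oct-4-en-2-yl]oxy}dimethylsilane | CC(C)(C)[Si](C)(C)O[C@H]1CC(C)=CC[C@@]2(C)C[C@@]12C#C[Si](C)(C)C
F9 | step 5 | tert-butyl{[(1S,2S,7S)-4,7-dimethyl-1-[1-(trimethylsilyloxy)ethenyl]bicyclo[5.1.0]oct-4-en-2-yl]oxy}dimethylsilane | CC(C)(C)[Si](C)(C)O[C@H]1CC(C)=CC[C@@]2(C)C[C@@]12C(=C)O[Si](C)(C)C
F10 | step 5 | tert-butyl{[(4S,8aR)-6,8a-dimethyl-3-(trimethylsilyloxy)-1,2,4,5,8,8a-hexahydroazulen-4-yl]oxy}dimethylsilane | CC(C)(C)[Si](C)(C)O[C@H]1CC(C)=CC[C@@]2(C)CCC(O[Si](C)(C)C)=C12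
F11 | step 8 | (3S,3aS,4S,8aR)-4-(tert-butyldimethylsilyloxy)-6,8a-dimethyl-3-(prop-1-en-2-yl)-1,2,3,3a,4,5,8,8a-octahydroazulen-3-ol | CC(C)(C)[Si](C)(C)O[C@H]1CC(C)=CC[C@@]2(C)CC[C@@](O)(C(C)=C)[C@H]12
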